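Molar hours are the measure of this flask. L reacts with G, so at each moment it decays pseudo-first-order at k·G, and the part left is exp(−kθ), where θ is the exposure, the time integral of the concentration of G.

all flasks: L 0.20 M

| charge | G | remark | time |
|---|---|---|---|
| ash | 0.33 M | run made earlier |  |
| cedar | 0.41 M | run made earlier |  |
| birch | 0.66 M | run made earlier |  |
| red | 0.500 M |  | 30 h |
| green | 0.300 M |  | 30 h |
| teal | 0.600 M |  | 30 h |
- ash (time / h: D / %, Z / %): 3.00: 6.0, 0.3; 6.00: 4.5, 0.6; 10.0: 3.5, 3.2; 12.0: 2.5, 2.3; 15.0: 1.4, 4.2
- cedar (time / h: D / %, Z / %): 1.33: 6.7, 0.3; 4.00: 6.0, 1.0; 8.00: 4.6, 2.3; 10.0: 3.5, 4.0; 15.0: 2.5, 6.5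
- birch (time / h: D / %, Z / %): 3.00: 9.5, 1.2; 6.00: 6.6, 5.4; 10.0: 2.7, 11.0; 12.0: 2.8, 13.1; 15.0: 1.7, 17.0

(readings scatter by 0.5 percentage points)
1. which of these holds the largest part of the L at the end of red (L / Q / Z / D)
2. which of these holds the largest part of the L at the end of green (L / Q / Z / D)
3. which of these holds the largest part of the L at the end of teal (L / Q / Z / D)
4. how much D is there at the end of red, in percent of the L charged
- the numbers in the tables scatter by 0.5 percentage points (one standard deviation)
- candidate steps: L + G -> E + D; D + G -> E + Q; Q + G -> E + Z; D -> J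

Taking D to follow L after the first hours, the fall of D in birch, from 9.5% to 1.7%, reads as a rate of loss of L of 0.143 /h. Taking G over that stretch as half of the L charge below its own charge, an estimate of this reckoning, gives

k = 0.256 /M/h, the loss of L per molar hour of exposure.

Turned round: for L to lead in red, it has to end above Z. At 15.0 h, Z reads as going with the square of the G charge: it rises by a factor of 4.05 from ash to birch, and no candidate step consumes Z. So red should hold

Z = 9.76% at 15.0 h,

and for L to stay above that mark up to 30 h, the mean G of red, θ over the time, has to lie below 0.303 M.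

Joining the two ends of red, G starts at 0.500 M and, at an assumed one and a half G per L lost, ends near 0.200 M. Then

mean G = 0.350 M, L = 6.80%,

so in this reckoning the mean G of red stands higher than that line, and L ends lower than the Z mark.

The forecast gave Z, L and Z for red, green and teal, with 0.5% of D in red, and called red “a close call”.

The flasks give Z, L and Z, with 0.645% of D in red. Red ends with 8.85% of L, which through k means a mean G of 0.316 M, and with 16.6% of Z.

    L + G → E + D (k = 0.260 /M/h)
    D + G → E + Q (k = 0.760 /M/h)
    Q + G → E + Z (k = 0.190 /M/h)
    D → J (k = 0.730 /h)

At 30 h in red, D turns into J 4.1 times as fast as into Q, and its half-life towards J alone, 0.95 h, is short against 30 h. J holds 65.8% there.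

Red read at 8.0 h has G at 69.0% of its charge, so the mean G is 0.422 M and k gives L = 42.1%. The flask holds 42.6%.

The earlier runs and the new flask were generated by integration with constants of no real substance, noise included.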